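**Plan**
1. Retrosynthesis: the formyl and then the isovaleryl C–C bonds are cut from the arene; the C2–H and benzylic C–H bonds are traced back to an enol ether and a benzylic C–O bond; the bornene is cut at C1–C6 and C4–C5 (retro-[4+2]); last, the aryl O–C2 bond (to a dienyl triflate) and the benzylic C–vinyl bond (to an aldehyde) are cut.
2. Enabling feature: bornane C1, C2, C3, C4 and C7 are a 1,5,5-trimethylcyclopentadiene carrying the ether oxygen on its 2-position, and C5–C6 is a vinyl group held to that oxygen by the arene and the benzylic carbon, so one type 2 intramolecular Diels–Alder reaction can close the carbocycle and the oxepane together.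
3. Forward order: arene and cyclopentadiene are joined by C–O coupling, the vinyl carbinol is made, its oxygen is tied to the neighbouring phenol oxygen in a six-membered silylene ring, the cycloaddition closes the norbornene six-membered ring and the oxepane at once, and the arene is acylated and formylated last.
4. Stereochemistry: the only external source is the catalytic asymmetric vinyl addition ((S)-carbinol). Locked in the silylene ring, this centre selects the diene face (C1, C4) and the tether forces C6 endo. C2 follows from exo hydride delivery enforced by the oxepane, and the carbinol centre is then reduced to CH2.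

Key step: step 8

Remark: terpene carbons are numbered as in bornane (C1 methyl-bearing bridgehead, C2 oxygen-bearing carbon, C6 the carbon carrying the benzylic carbon Cb, C7 the CMe2 bridge). The facial sense of (−)-MIB is assumed to be the one it shows with benzaldehyde. TIPS = triisopropylsilyl, MOM = methoxymethyl.

Step 1
Reactants: 1 2,4,6-trihydroxybenzaldehyde
Product: 2 2-hydroxy-4,6-bis[(triisopropylsilyl)oxy]benzaldehyde
Conditions: i-Pr3SiCl (2.2 equiv), imidazole, DMF, 0 °C → rt
Reagents that add atoms: chlorotriisopropylsilane, CC(C)[Si](Cl)(C(C)C)C(C)C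
Why: Silyl ether formation in which the 4-OH and one 2-OH react while the last ortho hydroxyl, held in the hydrogen bond to the formyl group, should stay free, as in the usual selective bis-protection of phloroglucinaldehyde.

Step 2
Reactants: 3 4,4-dimethylcyclopent-2-en-1-one
Product: 5 4,4,5-trimethylcyclopent-2-en-1-one (racemic), via lithium dienolate 4 (not isolated)
Conditions: LiN(i-Pr)2, THF, −78 °C; MeI, −78 → 0 °C
Reagents that add atoms: iodomethane, CI
Why: Kinetic α'-deprotonation (C5 carries the only acidic hydrogens because C4 is quaternary) and SN2 methylation of the cross-conjugated enolate, the new centre being racemic and planarised again in step 3.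

Step 3
Reactants: 5 4,4,5-trimethylcyclopent-2-en-1-one
Product: 7 2,3,3-trimethylcyclopenta-1,4-dien-1-yl trifluoromethanesulfonate, via potassium dienolate 6 (not isolated)
Conditions: KN(SiMe3)2, THF, −78 °C; PhNTf2, −78 → 0 °C
Reagents that add atoms: N-phenylbis(trifluoromethanesulfonimide), O=S(=O)(N(c1ccccc1)S(=O)(=O)C(F)(F)F)C(F)(F)F
Why: Enol triflate formation, in which the single remaining α-hydrogen is removed and the dienolate is O-sulfonylated to a cyclopentadiene whose sp3 carbon is quaternary and therefore cannot shift hydrogen and dimerises only slowly.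

Step 4
Reactants: 2 2-hydroxy-4,6-bis[(triisopropylsilyl)oxy]benzaldehyde; 7 2,3,3-trimethylcyclopenta-1,4-dien-1-yl trifluoromethanesulfonate
Product: 8 2-[(2,3,3-trimethylcyclopenta-1,4-dien-1-yl)oxy]-4,6-bis[(triisopropylsilyl)oxy]benzaldehyde
Conditions: Pd(OAc)2 (5 mol%), t-BuXPhos (10 mol%), K3PO4, toluene, 90 °C
Reagents that add atoms: none
Why: Palladium-catalysed C–O cross-coupling of an alkenyl triflate with a phenol (Buchwald–Hartwig-type etherification), in which the bulky biaryl phosphine drives C–O reductive elimination and the alkenylpalladium intermediate cannot undergo β-hydride elimination.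

Step 5
Reactants: 8 2-[(2,3,3-trimethylcyclopenta-1,4-dien-1-yl)oxy]-4,6-bis[(triisopropylsilyl)oxy]benzaldehyde; 9 vinylmagnesium bromide
Product: 10 (1S)-1-{2-[(2,3,3-trimethylcyclopenta-1,4-dien-1-yl)oxy]-4,6-bis[(triisopropylsilyl)oxy]phenyl}prop-2-en-1-ol
Conditions: (CH2=CH)2Zn [from 9 and ZnCl2, Et2O; salts removed with 1,4-dioxane], (−)-MIB (10 mol%), toluene, 0 °C; aq. NH4Cl
Reagents that add atoms: divinylzinc, C=C[Zn]C=C (made in the flask from 9)
Why: Amino-alcohol-catalysed enantioselective addition of an alkenylzinc reagent to an aryl aldehyde (Noyori–Oppolzer type), in which (−)-MIB [(2S)-3-exo-morpholinoisoborneol] should deliver the vinyl group to the Si face and so give the (S)-carbinol, the non-chelating silyl ethers keeping the uncatalysed pathway slow.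

Step 6
Reactants: 10 the (S)-carbinol
Product: 11 4-[(1S)-1-hydroxyprop-2-en-1-yl]-5-[(2,3,3-trimethylcyclopenta-1,4-dien-1-yl)oxy]benzene-1,3-diol
Conditions: Bu4NF (2.5 equiv), AcOH (2.5 equiv), THF, 0 °C → rt; crude product used directly
Reagents that add atoms: none
Why: Fluoride cleavage of the two aryl silyl ethers (and of any silyl group that migrated to the carbinol oxygen) under buffered conditions that should neither ionise the benzylic alcohol nor touch the stereocentre.

Step 7
Reactants: 11 the triol
Product: 13 (4S)-2,2-di-tert-butyl-4-ethenyl-5-[(2,3,3-trimethylcyclopenta-1,4-dien-1-yl)oxy]-7-[(triisopropylsilyl)oxy]-4H-1,3,2-benzodioxasiline, via mono-TIPS ether 12 (not isolated)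
Conditions: i-Pr3SiCl (1.05 equiv), imidazole, CH2Cl2, −20 °C; then t-Bu2Si(OTf)2, 2,6-lutidine, 0 °C
Reagents that add atoms: chlorotriisopropylsilane, CC(C)[Si](Cl)(C(C)C)C(C)C; di-tert-butylsilyl bis(trifluoromethanesulfonate), CC(C)(C)[Si](OS(=O)(=O)C(F)(F)F)(OS(=O)(=O)C(F)(F)F)C(C)(C)C
Why: The bulky silyl chloride should take the unhindered para hydroxyl, after which the silylene bis-triflate bridges the remaining ortho phenol and the carbinol (cyclic silylene protection of a 1,3-diol) without breaking a bond at the stereocentre, and the six-membered ring fixes the benzylic C–O bond in the arene plane as step 8 requires.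

Step 8
Reactants: 13 the silylene-bridged dienyl aryl ether
Product: 14 silylene-bridged oxepane-fused 2-aryloxyborn-2-ene
Conditions: toluene (0.01 M, degassed), BHT, 2,6-lutidine (0.1 equiv), sealed tube, 200 °C
Reagents that add atoms: none
Why: Heating brings the tethered vinyl group under the s-cis-locked cyclopentadiene, and a concerted suprafacial [4+2] cycloaddition forms C1–C6 and C4–C5, the quaternary CMe2 carbon excluding 1,5-hydrogen shifts of the diene. The closest known reactions are type 2 intramolecular Diels–Alder reactions of 2-tethered dienes, which give 1,3-bridged bridgehead alkenes, and thermal cycloadditions of cyclopentadienes to unactivated alkenes. The six-membered carbocycle of the norbornene closes by the [4+2] itself, and the oxepane closes through the C1–C6 bond in the 1,3-bridged mode, because the four-atom O–aryl–CH tether can only bring the inner alkene carbon to C1 and only with the benzylic carbon endo. C6 is therefore fixed by the tether, and C1 and C4 are fixed together by the diene face that is used. That face is chosen by the (4S) centre: in the seven-membered transition state the arene-plane position beside the ortho oxygen, where the silylene ring holds the benzylic C–O bond, is the one anti to the forming C1–C6 bond and pointing away from the bicycle, so the benzylic hydrogen eclipses the alkene next to the C5 endo hydrogen, whereas the other face would need this oxygen out of the arene plane, which the ring forbids. Without the ring a benzylic oxygen would have to choose between clashing with the ortho oxygen and sitting under the bicycle, so the silylene is what should make regio-, endo- and facial selectivity all substrate-imposed.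

Step 9
Reactants: 14 the cycloadduct
Product: 16 core diphenol, via desilylated triol 15 (not isolated)
Conditions: Bu4NF, THF, 0 °C; aq. NH4Cl; crude 15: Et3SiH (6 equiv), CF3CO2H, CH2Cl2, −20 → 0 °C
Reagents that add atoms: none
Why: Fluoride removes both silicon groups and ionic hydrogenation follows, in which C-protonation of the enol ether gives the C2 oxocarbenium ion that can accept hydride only on the exo face because the oxepane holds the oxygen endo (this sets C2), while the freed ortho-hydroxybenzyl alcohol ionises to a cation stabilised by three ring oxygens that the silane reduces to CH2.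

Step 10
Reactants: 16 core diphenol
Product: 17 bis-MOM ether of 16
Conditions: MOMCl, i-Pr2NEt, CH2Cl2, 0 °C → rt
Reagents that add atoms: chloromethyl methyl ether, COCCl
Why: O-alkylation of both phenols (MOM ether formation), which installs the two directing groups for step 11.

Step 11
Reactants: 17 bis-MOM ether; 18 3-methylbutanal
Product: 20 benzylic carbinol (mixture of epimers at the new carbinol carbon), via aryllithium 19 (not isolated)
Conditions: n-BuLi, TMEDA, THF, 0 °C; then 18, −78 °C; aq. NH4Cl
Reagents that add atoms: none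
Why: Directed ortho-metalation at the ring position flanked by both MOM ethers (the other free position has only one MOM neighbour) and 1,2-addition of the aryllithium to the aldehyde, the new carbinol centre being oxidised away in step 12.

Step 12
Reactants: 20 benzylic carbinol
Product: 21 aryl isobutyl ketone (bis-MOM)
Conditions: Dess–Martin periodinane, NaHCO3, CH2Cl2, rt
Reagents that add atoms: none
Why: Dess–Martin oxidation of a secondary benzylic alcohol under buffered conditions that should leave the MOM ethers and the alkyl aryl ether intact.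

Step 13
Reactants: 21 ketone
Product: 22 des-formyl target
Conditions: HCl (3 M), MeOH, 40 °C
Reagents that add atoms: none
Why: Acid-catalysed acetal exchange with methanol removes both MOM groups, while the oxepane ether has an endo (bornyl-type) C–O bond without σ-participation and should not ionise.

Step 14
Reactants: 22 des-formyl target
Product: 24 CNP0246493.1, via chloro(methoxy)methyl arene 23 (not isolated)
Conditions: Cl2CHOMe, TiCl4, CH2Cl2, −20 → 0 °C; then H2O
Reagents that add atoms: dichloromethyl methyl ether, COC(Cl)Cl; water, O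
Why: Rieche formylation (Friedel–Crafts alkylation by the chloro(methoxy)methyl cation, then hydrolysis) at the only free ring position, which is ortho to one phenol and para to the other.

**Compound list**
1 | 2,4,6-trihydroxybenzaldehyde | O=Cc1c(O)cc(O)cc1O | starting material
2 | 2-hydroxy-4,6-bis[(triisopropylsilyl)oxy]benzaldehyde | O=Cc1c(O)cc(O[Si](C(C)C)(C(C)C)C(C)C)cc1O[Si](C(C)C)(C(C)C)C(C)C | intermediate
3 | 4,4-dimethylcyclopent-2-en-1-one | CC1(C)C=CC(=O)C1 | starting material
4 | lithium 3,3-dimethylcyclopenta-1,4-dien-1-olate | [Li]OC1=CC(C)(C)C=C1 | intermediate (not isolated)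
5 | 4,4,5-trimethylcyclopent-2-en-1-one (racemic) | CC1C(=O)C=CC1(C)C | intermediate
6 | potassium 2,3,3-trimethylcyclopenta-1,4-dien-1-olate | [K]OC1=C(C)C(C)(C)C=C1 | intermediate (not isolated)
7 | 2,3,3-trimethylcyclopenta-1,4-dien-1-yl trifluoromethanesulfonate (2-triflyloxy-1,5,5-trimethylcyclopenta-1,3-diene) | CC1=C(OS(=O)(=O)C(F)(F)F)C=CC1(C)C | intermediate
8 | 2-[(2,3,3-trimethylcyclopenta-1,4-dien-1-yl)oxy]-4,6-bis[(triisopropylsilyl)oxy]benzaldehyde | CC1=C(Oc2cc(O[Si](C(C)C)(C(C)C)C(C)C)cc(O[Si](C(C)C)(C(C)C)C(C)C)c2C=O)C=CC1(C)C | intermediate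
9 | vinylmagnesium bromide | C=C[Mg]Br | starting material
10 | (1S)-1-{2-[(2,3,3-trimethylcyclopenta-1,4-dien-1-yl)oxy]-4,6-bis[(triisopropylsilyl)oxy]phenyl}prop-2-en-1-ol | CC1=C(Oc2cc(O[Si](C(C)C)(C(C)C)C(C)C)cc(O[Si](C(C)C)(C(C)C)C(C)C)c2[C@@H](O)C=C)C=CC1(C)C | intermediate
11 | 4-[(1S)-1-hydroxyprop-2-en-1-yl]-5-[(2,3,3-trimethylcyclopenta-1,4-dien-1-yl)oxy]benzene-1,3-diol | CC1=C(Oc2cc(O)cc(O)c2[C@@H](O)C=C)C=CC1(C)C | intermediate
12 | 2-[(1S)-1-hydroxyprop-2-en-1-yl]-3-[(2,3,3-trimethylcyclopenta-1,4-dien-1-yl)oxy]-5-[(triisopropylsilyl)oxy]phenol | CC1=C(Oc2cc(O[Si](C(C)C)(C(C)C)C(C)C)cc(O)c2[C@@H](O)C=C)C=CC1(C)C | intermediate (not isolated)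
13 | (4S)-2,2-di-tert-butyl-4-ethenyl-5-[(2,3,3-trimethylcyclopenta-1,4-dien-1-yl)oxy]-7-[(triisopropylsilyl)oxy]-4H-1,3,2-benzodioxasiline (precursor of the key step) | CC1=C(Oc2cc(O[Si](C(C)C)(C(C)C)C(C)C)cc(O3)c2[C@@H](O[Si]3(C(C)(C)C)C(C)(C)C)C=C)C=CC1(C)C | intermediate
14 | key-step product: (1R,4R,6R)-1,7,7-trimethylbicyclo[2.2.1]hept-2-ene (bornane numbering) with the aryl ether oxygen on C2 and, endo on C6, the benzylic carbon (S); the benzylic oxygen and the ortho phenol oxygen are bridged by Si(t-Bu)2, para OTIPS | O1c2cc(O[Si](C(C)C)(C(C)C)C(C)C)cc3c2[C@@H](O[Si]1(C(C)(C)C)C(C)(C)C)[C@@H]1C[C@@H]4C=C(O3)[C@@]1(C)C4(C)C | intermediate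
15 | desilylated cycloadduct: enol ether as in 14, free benzylic (S)-OH and two free phenols | Oc1cc(O)cc2c1[C@@H](O)[C@@H]1C[C@@H]3C=C(O2)[C@@]1(C)C3(C)C | intermediate (not isolated)
16 | core diphenol: (1R,2S,4R,6S)-bornane with 2-endo aryl ether oxygen and 6-endo CH2, both on adjacent positions of a 3,5-dihydroxyphenyl ring (oxepane) | c1c(O)cc2c(c1O)C[C@@H]1C[C@@H]3C[C@H](O2)[C@@]1(C)C3(C)C | intermediate
17 | bis(methoxymethyl) ether of 16 | c1c(OCOC)cc2c(c1OCOC)C[C@@H]1C[C@@H]3C[C@H](O2)[C@@]1(C)C3(C)C | intermediate
18 | 3-methylbutanal | CC(C)CC=O | starting material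
19 | aryllithium of 17, lithiated between the two MOM ethers | [Li]c1c(OCOC)cc2c(c1OCOC)C[C@@H]1C[C@@H]3C[C@H](O2)[C@@]1(C)C3(C)C | intermediate (not isolated)
20 | 1-aryl-3-methylbutan-1-ol from 19 and 18 (epimers at the carbinol carbon) | CC(C)CC(O)c1c(OCOC)cc2c(c1OCOC)C[C@@H]1C[C@@H]3C[C@H](O2)[C@@]1(C)C3(C)C | intermediate
21 | 1-aryl-3-methylbutan-1-one, bis-MOM ether | CC(C)CC(=O)c1c(OCOC)cc2c(c1OCOC)C[C@@H]1C[C@@H]3C[C@H](O2)[C@@]1(C)C3(C)C | intermediate
22 | des-formyl target (free acylphloroglucinol ether) | CC(C)CC(=O)c1c(O)cc2c(c1O)C[C@@H]1C[C@@H]3C[C@H](O2)[C@@]1(C)C3(C)C | intermediate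
23 | chloro(methoxy)methyl arene formed from 22 before hydrolysis | CC(C)CC(=O)c1c(O)c(C(Cl)OC)c2c(c1O)C[C@@H]1C[C@@H]3C[C@H](O2)[C@@]1(C)C3(C)C | intermediate (not isolated)
24 | CNP0246493.1: isovaleryl formyl phloroglucinol bridged by its ether oxygen (2-endo) and benzylic CH2 (6-endo) to (1R,2S,4R,6S)-bornane | CC(C)CC(=O)c1c(O)c(C=O)c2c(c1O)C[C@@H]1C[C@@H]3C[C@H](O2)[C@@]1(C)C3(C)C | target

**Step count and risks**
Total steps: 14. Longest linear sequence: 13 steps (3 → 24, steps 2 to 14).

Steps most likely to fail:

1. Step 8. The cycloaddition may be too slow below the temperature at which the dienyl ether decomposes, because the alkene is unactivated, the gem-dimethyl bridge shields both diene faces and the 1,3-bridged transition state is strained. Fallback, from 13 back to 14: cross-metathesis of 13 with phenyl vinyl sulfone (second-generation Hoveyda–Grubbs catalyst, CH2Cl2, 40 °C) should give the (E)-vinyl sulfone F1. In F1 the electron-rich diene terminus C1 attacks the β-carbon of an activated dienophile, so the same intramolecular cycloaddition should run near 110–130 °C and give the 5-exo-phenylsulfonyl cycloadduct F2. Reductive desulfonylation (Na/Hg, Na2HPO4, MeOH/THF) then returns to 14.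

2. Step 5. Vinyl transfer to an aldehyde with two bulky ortho oxygen substituents may be slow, so that uncatalysed addition erodes the enantiomeric purity.

3. Step 4. The hydrogen-bonded, weakly nucleophilic phenoxide may attack the sulfur of the triflate (returning enone 5) faster than C–O reductive elimination occurs. Fallback, from 7 back to 8: Miyaura borylation of 7 (B2pin2, PdCl2(PPh3)2, PPh3, KOPh, toluene, 50 °C) gives the dienylboronate F3, which is joined to phenol 2 by Chan–Lam coupling (Cu(OAc)2, pyridine, 4 Å sieves, air, CH2Cl2, rt) to give 8.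

Further compounds
F1 | step 8 | (4S)-2,2-di-tert-butyl-4-[(E)-2-(phenylsulfonyl)ethenyl]-5-[(2,3,3-trimethylcyclopenta-1,4-dien-1-yl)oxy]-7-[(triisopropylsilyl)oxy]-4H-1,3,2-benzodioxasiline | CC1=C(Oc2cc(O[Si](C(C)C)(C(C)C)C(C)C)cc(O3)c2[C@@H](O[Si]3(C(C)(C)C)C(C)(C)C)/C=C/S(=O)(=O)c2ccccc2)C=CC1(C)C
F2 | step 8 | cycloadduct 14 carrying an exo phenylsulfonyl group on C5 | O1c2cc(O[Si](C(C)C)(C(C)C)C(C)C)cc3c2[C@@H](O[Si]1(C(C)(C)C)C(C)(C)C)[C@@H]1[C@@H](S(=O)(=O)c5ccccc5)[C@@H]4C=C(O3)[C@@]1(C)C4(C)C
F3 | step 4 | 4,4,5,5-tetramethyl-2-(2,3,3-trimethylcyclopenta-1,4-dien-1-yl)-1,3,2-dioxaborolane | CC1=C(B2OC(C)(C)C(C)(C)O2)C=CC1(C)C
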